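Readings and results were computed on assumed constants; the scatter is artificial.

At early times the midnight and spring runs have made little Z, so their first readings stand closest to the starting rate r.

all flasks: X 220 mM
- midnight: G 200 mM; E 4.00 mM
- spring: G 200 mM; E 2.00 mM
- summer: G 400 mM; E 8.00 mM; time 120 min

| midnight run: time / min | midnight run: [Z] / mM | spring run: time / min | spring run: [Z] / mM |
|---|---|---|---|
| 15 | 32.9 | 15 | 7.8 |
| 30 | 53.5 | 30 | 13.1 |
| 45 | 66.0 | 45 | 15.7 |
| 60 | 74.4 | 60 | 18.3 |
| 75 | 80.4 | 75 | 20.3 |
| 90 | 84.5 | 90 | 17.9 |
| 100 | 85.3 | 100 | 22.0 |
| 120 | 85.9 | 120 | 20.7 |

(standard deviation of a reading: 1 mM)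

- Overall: G + X -> Z, with E as catalyst.
- Constant volume, constant temperature.
- Readings of a species count what is bound in complexes too.
- "The second partner" is X.
- An order is taken over about fifteen percent of the charge, up and down.

- order of the initial rate in [E], near the charge of the midnight run, the rate being that where two percent of its G are Z
- Z in the summer run at 120 min, as a share of the G charged

At 15 min the midnight run reads 32.9 mM of Z and the spring run 7.8 mM. These runs differ in E and share their G and X charges. The order n in E is the power to which the rate follows E. On a base-ten log scale it is a rise of 0.625 in these first readings over 0.301 in E, so n reads as 2.08.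

Neither run keeps its rate. The midnight run flattens near 85.9 mM with 114 mM of G unconverted. If a rate fades by a fixed fraction per minute, the part of the final Z still unmade falls as exp(−t/τ), and the final Z is r times τ, the reach time. The unmade part at the first midnight reading gives τ as 31.1 min. This τ gives the midnight run 53.2 mM of Z at 30 min, where the reading is 53.5 mM. The spring readings give τ as 31.7 min, about the same.

My reckoning for the summer run takes the midnight r as final Z over τ, 2.77 mM/min, and carries it up by n, to 11.7 mM/min, although neither earlier run gives an order in G. Times τ this gives 364 mM, more than the 220 mM of X. X is then the limiting reagent, and the share is 55.0%.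

The forecast gives 2 and 53.5%, a share below mine, with the words “so X limits”.

The flask gives 2.1 and 39.2%.

    E + G ⇌ EG, settled at all times (48.50 /M)
    E + X ⇌ EX, settled at all times (12.60 /M)
    EG + EX → Z + 2 E (1128 /M/min)
    EG → Gy + G (0.02088 /min)

The summer run stands at 157 mM of Z at 120 min, 63.0 mM below the X charge, and below the 364 mM that the projected 11.7 mM/min gave with the midnight τ of 31.1 min. The turning of EG into Gy + G takes 16 percentage points from the summer run: the same run without that step reaches 55.0%.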